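**Plan**

1. Retrosynthesis first removes the aroate at the C3 oxygen, the C6 methyl and the C5=C6 unsaturation, and returns the C4 carbinol to a ketone. It then cuts C3a–C8a and C7–C8, the two bonds of a de Mayo reaction, back to a cyclopentane-1,3-dione enol carbonate whose C2 carries the C3 carbinol and a 3-methylbut-3-enyl tether.
2. Enabling feature: ring A has oxygen on C4 and C7, which are 1,5-related through C3a, C8a and C8. C8 and C8a are the two alkene carbons inserted between the former dione carbons (C7 and C3a), and the C3a–C8a bond also closes ring B.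
3. Further cuts: the dione ring by intramolecular Claisen condensation, the acyl–CH2 bond to methyl acrylate (Stetter), the aldehyde back to a Sharpless epoxy alcohol, and the trisubstituted alkene at its C–CH2 bond (enol triflate plus homoallyl Grignard reagent).
4. Forward: the chain is joined first, the five-membered dione ring second. Ring B (photochemical 1,5-closure) and ring A (retro-aldol expansion of the dione ring) then arise in one step, and ring A is functionalised last.
5. Stereochemistry: C3 comes from the Sharpless epoxidation (D-(−)-tartrate). C8a follows from C3 through a hydrogen-bond-fixed rotamer in the photocycloaddition. C3a is set by equilibration to the trans ring fusion, and C4 by hydroxyl-directed hydride delivery from the C3 hydroxyl.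

Key step: step 12

Remark: locants follow the hydroazulene skeleton of the target (C3 isopropyl carbinol, C3a ring-fusion CH, C4 secondary carbinol, C5=C6, C7 ketone, C8 CH2, C8a methyl-bearing carbon; ring A seven-membered, ring B five-membered). 4-Bromo-2-methylbut-1-ene is taken as a commercial starting material.

**Route**

Step 1
Reactants: 1 ethyl 4-methyl-3-oxopentanoate
Product: 2 ethyl (2Z)-4-methyl-3-{[(trifluoromethyl)sulfonyl]oxy}pent-2-enoate
Conditions: NaH, Et2O, 0 °C; then Tf2O, 0 °C
Reagents that add atoms: trifluoromethanesulfonic anhydride, O=S(=O)(OS(=O)(=O)C(F)(F)F)C(F)(F)F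
Why: O-Sulfonylation of the chelated sodium enolate of a β-keto ester (enol triflate formation) should give the Z isomer with the triflate cis to the ester, and this geometry later places the isopropyl group trans to the hydroxymethyl carbon.

Step 2
Reactants: 2 ethyl (2Z)-4-methyl-3-{[(trifluoromethyl)sulfonyl]oxy}pent-2-enoate; 3 4-bromo-2-methylbut-1-ene
Product: 5 ethyl (2E)-6-methyl-3-(propan-2-yl)hepta-2,6-dienoate, via Grignard reagent 4 (not isolated)
Conditions: 3, Mg, THF, rt; then 2, Fe(acac)3 (5 mol %), THF/NMP, −30 °C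
Reagents that add atoms: none
Why: Iron-catalysed Kumada-type cross-coupling of an enol triflate with an alkylmagnesium halide is fast at low temperature, tolerates the ester and replaces the triflate with retention of alkene geometry, so the homoallyl chain ends cis to the ester.

Step 3
Reactants: 5 ethyl (2E)-6-methyl-3-(propan-2-yl)hepta-2,6-dienoate
Product: 6 (2E)-6-methyl-3-(propan-2-yl)hepta-2,6-dien-1-ol
Conditions: iBu2AlH (2.2 equiv), CH2Cl2, −78 °C
Reagents that add atoms: none
Why: 1,2-Reduction of an α,β-unsaturated ester by iBu2AlH gives the allylic alcohol without touching either alkene or the alkene geometry.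

Step 4
Reactants: 6 (2E)-6-methyl-3-(propan-2-yl)hepta-2,6-dien-1-ol
Product: 7 [(2R,3R)-3-(3-methylbut-3-en-1-yl)-3-(propan-2-yl)oxiran-2-yl]methanol
Conditions: Ti(OiPr)4 (10 mol %), D-(−)-diisopropyl tartrate (12 mol %), tBuOOH, 4 Å MS, CH2Cl2, −20 °C
Reagents that add atoms: tert-butyl hydroperoxide, CC(C)(C)OO
Why: Sharpless asymmetric epoxidation acts only on the allylic alcohol, and with the D-(−)-tartrate ligand oxygen should be delivered to the face that makes the fully substituted epoxide carbon R (the future C3 configuration); as in nerol, an unbranched chain sits cis to the hydroxymethyl group and the branched group trans to it, a pattern that is epoxidised with high enantioselectivity.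

Step 5
Reactants: 7 [(2R,3R)-3-(3-methylbut-3-en-1-yl)-3-(propan-2-yl)oxiran-2-yl]methanol
Product: 8 (3S)-6-methyl-3-(propan-2-yl)hept-6-ene-1,3-diol
Conditions: NaAlH2(OCH2CH2OMe)2 (Red-Al), THF, 0 °C → rt
Reagents that add atoms: none
Why: The hydroxyl-bound aluminate delivers hydride to C2 of the 2,3-epoxy alcohol (Red-Al opening to a 1,3-diol), which is also the only epoxide carbon open to SN2 attack, so the tertiary C–O bond and its configuration are untouched.

Step 6
Reactants: 8 (3S)-6-methyl-3-(propan-2-yl)hept-6-ene-1,3-diol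
Product: 9 (3S)-6-methyl-3-(propan-2-yl)-1,3-bis[(triethylsilyl)oxy]hept-6-ene
Conditions: Et3SiOTf (2.5 equiv), 2,6-lutidine, CH2Cl2, −78 → 0 °C
Reagents that add atoms: triethylsilyl trifluoromethanesulfonate, CC[Si](CC)(CC)OS(=O)(=O)C(F)(F)F
Why: A silyl triflate with 2,6-lutidine silylates the hindered tertiary alcohol as well as the primary one, giving the bis-silyl ether needed for the selective oxidation that follows.

Step 7
Reactants: 9 (3S)-6-methyl-3-(propan-2-yl)-1,3-bis[(triethylsilyl)oxy]hept-6-ene
Product: 10 (3S)-6-methyl-3-(propan-2-yl)-3-[(triethylsilyl)oxy]hept-6-enal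
Conditions: (COCl)2, DMSO, CH2Cl2, −78 → −40 °C; then Et3N, −78 °C → rt
Reagents that add atoms: none
Why: Under Swern conditions the chlorosulfonium salt cleaves the unhindered primary triethylsilyl ether and oxidises it in the same flask to the aldehyde, while the tertiary silyl ether is too hindered to react.

Step 8
Reactants: 10 (3S)-6-methyl-3-(propan-2-yl)-3-[(triethylsilyl)oxy]hept-6-enal; 11 methyl acrylate
Product: 12 methyl (6S)-9-methyl-4-oxo-6-(propan-2-yl)-6-[(triethylsilyl)oxy]dec-9-enoate
Conditions: 3-benzyl-5-(2-hydroxyethyl)-4-methylthiazolium chloride (20 mol %), Et3N, dioxane, 80 °C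
Reagents that add atoms: none
Why: In the Stetter reaction the thiazolium carbene turns the unhindered aliphatic aldehyde into an acyl anion equivalent that adds 1,4 to the acrylate and gives the 4-oxo ester directly, the closed-shell intermediate ignoring the unactivated 1,1-disubstituted alkene.

Step 9
Reactants: 12 methyl (6S)-9-methyl-4-oxo-6-(propan-2-yl)-6-[(triethylsilyl)oxy]dec-9-enoate
Product: 13 2-{(3R)-2,6-dimethyl-3-[(triethylsilyl)oxy]hept-6-en-3-yl}-3-hydroxycyclopent-2-en-1-one (enol form of the cyclopentane-1,3-dione)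
Conditions: KOtBu (2.2 equiv), THF, 0 °C → rt; then 1 M HCl to pH 3, 0 °C
Reagents that add atoms: none
Why: Intramolecular Claisen (Dieckmann-type) condensation of a 4-oxoalkanoate is the standard entry to 2-substituted cyclopentane-1,3-diones: only the enolate on the carbinol side of the ketone can reach the ester through a five-membered transition state, and irreversible formation of the stabilised dione enolate drives the closure.

Step 10
Reactants: 13 2-{(3R)-2,6-dimethyl-3-[(triethylsilyl)oxy]hept-6-en-3-yl}-3-hydroxycyclopent-2-en-1-one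
Product: 14 benzyl 2-{(3R)-2,6-dimethyl-3-[(triethylsilyl)oxy]hept-6-en-3-yl}-3-oxocyclopent-1-en-1-yl carbonate
Conditions: BnOCOCl, pyridine, CH2Cl2, 0 °C
Reagents that add atoms: benzyl chloroformate, O=C(Cl)OCc1ccccc1
Why: The vinylogous acid is acylated on oxygen by the chloroformate (enol carbonate formation), which fixes one enol form, removes the acidic proton that would promote retro-aldol loss of the side chain once the silyl group is gone, and disfavours photochemical acyl shift in the key step.

Step 11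
Reactants: 14 benzyl 2-{(3R)-2,6-dimethyl-3-[(triethylsilyl)oxy]hept-6-en-3-yl}-3-oxocyclopent-1-en-1-yl carbonate
Product: 15 benzyl 2-[(3R)-3-hydroxy-2,6-dimethylhept-6-en-3-yl]-3-oxocyclopent-1-en-1-yl carbonate
Conditions: 48% aq. HF, MeCN, 0 °C
Reagents that add atoms: none
Why: Acidic fluoride cleaves the triethylsilyl ether without attacking the enol carbonate, and the product is an α-(1-hydroxyalkyl) enone of the Morita–Baylis–Hillman type, which has no enolisable path to retro-aldol cleavage.

Step 12
Reactants: 15 benzyl 2-[(3R)-3-hydroxy-2,6-dimethylhept-6-en-3-yl]-3-oxocyclopent-1-en-1-yl carbonate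
Product: 18 (3R,3aR,8aR)-3-hydroxy-8a-methyl-3-(propan-2-yl)octahydroazulene-4,7-dione, via cyclobutane photoadduct 16 (not isolated), via cyclobutanol 17 (not isolated)
Conditions: hν (350 nm), degassed cyclohexane/CH2Cl2, 0.005 M, 10 °C; then H2 (1 atm), 10% Pd/C, EtOAc, rt; then DBU (0.1 equiv), CH2Cl2, rt
Reagents that add atoms: none
Why: The triplet of the 3-acyloxy enone should bond through its α-carbon to the internal alkene carbon in a 1,5-closure (5-exo) that forms ring B, and the 1,4-biradical then closes between the terminal CH2 and the oxygen-bearing carbon to give the cis-fused cyclobutane 16; hydrogenolysis of the benzyl carbonate frees cyclobutanol 17, a strained β-hydroxy ketone whose retro-aldol cleavage inserts the two alkene carbons into the former dione ring and so expands it to the seven-membered ring A. The closest known reactions are intramolecular de Mayo reactions of 2-(pent-4-enyl)cycloalkane-1,3-dione enol esters and enol carbonates to fused cycloheptanediones, and hydroxyl-directed intramolecular enone–alkene photocycloadditions in aprotic solvents. The quaternary C8a centre is controlled by C3: in a solvent that cannot accept hydrogen bonds the tertiary hydroxyl is bound to the enone carbonyl, which holds the C–O bond in the enone plane on the carbonyl side and leaves the tether and the isopropyl group on opposite faces beside the carbonate-bearing carbon, so that cyclobutane formation on the tether face puts the oxygen cis to the future C8a methyl and the isopropyl group cis to C8. C3a is set when the liberated enol ketonises and is then equilibrated by DBU to the trans ring fusion, in which the C4 carbonyl carbon avoids the isopropyl group and keeps the hydroxyl–carbonyl hydrogen bond. The step needs straight rather than crossed addition, which the three-atom tether secures through the five-membered first closure, and it needs the carbonate and the long wavelength so that acyl shift of the enol derivative and photolysis of the product ketones do not compete.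

Step 13
Reactants: 18 (3R,3aR,8aR)-3-hydroxy-8a-methyl-3-(propan-2-yl)octahydroazulene-4,7-dione
Product: 19 (3R,3aS,4S,8aR)-3,4-dihydroxy-8a-methyl-3-(propan-2-yl)octahydroazulen-7(1H)-one
Conditions: Me4NBH(OAc)3, MeCN/AcOH, −20 °C
Reagents that add atoms: none
Why: In the Evans–Saksena reduction the triacetoxyborohydride exchanges onto the C3 hydroxyl and delivers hydride intramolecularly to the C4 carbonyl on the face on which that oxygen lies (the face of the angular methyl), giving the 4S carbinol with the 1,3-anti diol relationship, while the C7 ketone, which has no directing hydroxyl, is not reduced.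

Step 14
Reactants: 19 (3R,3aS,4S,8aR)-3,4-dihydroxy-8a-methyl-3-(propan-2-yl)octahydroazulen-7(1H)-one
Product: 20 (3R,3aS,4S,8aR)-4-[(tert-butyldimethylsilyl)oxy]-3-hydroxy-8a-methyl-3-(propan-2-yl)octahydroazulen-7(1H)-one
Conditions: tBuMe2SiOTf (1.1 equiv), 2,6-lutidine, CH2Cl2, −78 °C
Reagents that add atoms: tert-butyldimethylsilyl trifluoromethanesulfonate, CC(C)(C)[Si](C)(C)OS(=O)(=O)C(F)(F)F
Why: At low temperature the silyl triflate discriminates the secondary from the far more hindered tertiary hydroxyl (selective silylation), leaving the tertiary alcohol free for acylation.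

Step 15
Reactants: 21 4-hydroxybenzoic acid
Product: 23 4-[(tert-butyldimethylsilyl)oxy]benzoyl chloride, via silyl ester 22 (not isolated)
Conditions: tBuMe2SiCl (2.2 equiv), imidazole, DMF, rt; then (COCl)2, DMF (cat.), CH2Cl2, 0 °C → rt
Reagents that add atoms: tert-butyl(chloro)dimethylsilane, CC(C)(C)[Si](C)(C)Cl; oxalyl chloride, ClC(=O)C(=O)Cl
Why: Exhaustive silylation followed by the known conversion of a silyl ester into an acid chloride with oxalyl chloride and catalytic DMF gives the phenol-protected acid chloride under neutral conditions that leave the aryl silyl ether intact.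

Step 16
Reactants: 20 (3R,3aS,4S,8aR)-4-[(tert-butyldimethylsilyl)oxy]-3-hydroxy-8a-methyl-3-(propan-2-yl)octahydroazulen-7(1H)-one; 23 4-[(tert-butyldimethylsilyl)oxy]benzoyl chloride
Product: 25 (3R,3aS,4S,8aR)-4-[(tert-butyldimethylsilyl)oxy]-8a-methyl-7-oxo-3-(propan-2-yl)decahydroazulen-3-yl 4-[(tert-butyldimethylsilyl)oxy]benzoate, via aroyl triflate 24 (not isolated)
Conditions: 23, AgOTf, CH2Cl2, −78 °C; then 20, pyridine, −78 → 0 °C
Reagents that add atoms: none
Why: An aroyl triflate, formed from the acid chloride and AgOTf, is one of the strongest acyl donors for hindered tertiary alcohols (acylation via acyl triflate), and because the method is not basic it avoids enolisation of the C7 ketone and migration of the neighbouring silyl group.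

Step 17
Reactants: 25 (3R,3aS,4S,8aR)-4-[(tert-butyldimethylsilyl)oxy]-8a-methyl-7-oxo-3-(propan-2-yl)decahydroazulen-3-yl 4-[(tert-butyldimethylsilyl)oxy]benzoate
Product: 27 (3R,3aS,4S,8aR)-4-[(tert-butyldimethylsilyl)oxy]-8a-methyl-7-oxo-3-(propan-2-yl)-1,2,3,3a,4,7,8,8a-octahydroazulen-3-yl 4-[(tert-butyldimethylsilyl)oxy]benzoate, via trimethylsilyl enol ether 26 (not isolated)
Conditions: LiN(iPr)2, Me3SiCl, THF, −78 °C; then Pd(OAc)2 (1.1 equiv), MeCN, rt
Reagents that add atoms: none
Why: Kinetic deprotonation occurs at C6 because C8 is neopentyl, and Saegusa–Ito oxidation of the resulting trimethylsilyl enol ether with Pd(OAc)2 gives the C5–C6 enone regiospecifically.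

Step 18
Reactants: 27 (3R,3aS,4S,8aR)-4-[(tert-butyldimethylsilyl)oxy]-8a-methyl-7-oxo-3-(propan-2-yl)-1,2,3,3a,4,7,8,8a-octahydroazulen-3-yl 4-[(tert-butyldimethylsilyl)oxy]benzoate
Product: 28 (3R,3aS,4R,8aR)-4-[(tert-butyldimethylsilyl)oxy]-6-iodo-8a-methyl-7-oxo-3-(propan-2-yl)-1,2,3,3a,4,7,8,8a-octahydroazulen-3-yl 4-[(tert-butyldimethylsilyl)oxy]benzoate
Conditions: I2, pyridine, CH2Cl2, rt
Reagents that add atoms: iodine, II
Why: Pyridine-mediated α-iodination of a cyclic enone (conjugate addition of pyridine, iodination of the enolate, elimination) places iodine on C6 only; the C4 descriptor changes by priority, not by geometry.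

Step 19
Reactants: 28 (3R,3aS,4R,8aR)-4-[(tert-butyldimethylsilyl)oxy]-6-iodo-8a-methyl-7-oxo-3-(propan-2-yl)-1,2,3,3a,4,7,8,8a-octahydroazulen-3-yl 4-[(tert-butyldimethylsilyl)oxy]benzoate
Product: 29 (3R,3aS,4S,8aR)-4-[(tert-butyldimethylsilyl)oxy]-6,8a-dimethyl-7-oxo-3-(propan-2-yl)-1,2,3,3a,4,7,8,8a-octahydroazulen-3-yl 4-[(tert-butyldimethylsilyl)oxy]benzoate
Conditions: Me4Sn, Pd2(dba)3 (5 mol %), AsPh3, CuI, NMP, 60 °C
Reagents that add atoms: tetramethylstannane, C[Sn](C)(C)C
Why: Stille coupling of an α-iodo enone with tetramethylstannane is a mild, neutral way to the 2-methyl enone and leaves the ester and both silyl ethers alone.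

Step 20
Reactants: 29 (3R,3aS,4S,8aR)-4-[(tert-butyldimethylsilyl)oxy]-6,8a-dimethyl-7-oxo-3-(propan-2-yl)-1,2,3,3a,4,7,8,8a-octahydroazulen-3-yl 4-[(tert-butyldimethylsilyl)oxy]benzoate
Product: 30 (3R,3aS,4S,8aR)-4-hydroxy-6,8a-dimethyl-7-oxo-3-(propan-2-yl)-1,2,3,3a,4,7,8,8a-octahydroazulen-3-yl 4-hydroxybenzoate
Conditions: HF·pyridine, pyridine, THF, 0 °C → rt
Reagents that add atoms: none
Why: Buffered HF·pyridine removes the aryl and the allylic secondary silyl ether (fluoride desilylation) under mildly acidic conditions, where neither migration of the aroyl group from the tertiary to the secondary oxygen nor isomerisation of the γ-hydroxy enone is expected.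

**Compound list**

1 | ethyl 4-methyl-3-oxopentanoate | CCOC(=O)CC(=O)C(C)C | starting material
2 | ethyl (2Z)-4-methyl-3-{[(trifluoromethyl)sulfonyl]oxy}pent-2-enoate | CCOC(=O)/C=C(/C(C)C)OS(=O)(=O)C(F)(F)F | intermediate
3 | 4-bromo-2-methylbut-1-ene | CC(=C)CCBr | starting material
4 | (3-methylbut-3-en-1-yl)magnesium bromide | CC(=C)CC[Mg]Br | intermediate
5 | ethyl (2E)-6-methyl-3-(propan-2-yl)hepta-2,6-dienoate | CCOC(=O)/C=C(/C(C)C)CCC(C)=C | intermediate
6 | (2E)-6-methyl-3-(propan-2-yl)hepta-2,6-dien-1-ol | OC/C=C(/C(C)C)CCC(C)=C | intermediate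
7 | [(2R,3R)-3-(3-methylbut-3-en-1-yl)-3-(propan-2-yl)oxiran-2-yl]methanol | CC(=C)CC[C@@]1(O[C@@H]1CO)C(C)C | intermediate
8 | (3S)-6-methyl-3-(propan-2-yl)hept-6-ene-1,3-diol | CC(=C)CC[C@@](CCO)(O)C(C)C | intermediate
9 | (3S)-6-methyl-3-(propan-2-yl)-1,3-bis[(triethylsilyl)oxy]hept-6-ene | CC(=C)CC[C@@](CCO[Si](CC)(CC)CC)(O[Si](CC)(CC)CC)C(C)C | intermediate
10 | (3S)-6-methyl-3-(propan-2-yl)-3-[(triethylsilyl)oxy]hept-6-enal | CC(=C)CC[C@@](CC=O)(O[Si](CC)(CC)CC)C(C)C | intermediate
11 | methyl acrylate | COC(=O)C=C | starting material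
12 | methyl (6S)-9-methyl-4-oxo-6-(propan-2-yl)-6-[(triethylsilyl)oxy]dec-9-enoate | CC(=C)CC[C@@](CC(=O)CCC(=O)OC)(O[Si](CC)(CC)CC)C(C)C | intermediate
13 | 2-{(3R)-2,6-dimethyl-3-[(triethylsilyl)oxy]hept-6-en-3-yl}-3-hydroxycyclopent-2-en-1-one (enolised 1,3-dione) | CC(=C)CC[C@@](C1=C(O)CCC1=O)(O[Si](CC)(CC)CC)C(C)C | intermediate
14 | benzyl 2-{(3R)-2,6-dimethyl-3-[(triethylsilyl)oxy]hept-6-en-3-yl}-3-oxocyclopent-1-en-1-yl carbonate | CC(=C)CC[C@@](C1=C(OC(=O)OCc2ccccc2)CCC1=O)(O[Si](CC)(CC)CC)C(C)C | intermediate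
15 | benzyl 2-[(3R)-3-hydroxy-2,6-dimethylhept-6-en-3-yl]-3-oxocyclopent-1-en-1-yl carbonate | CC(=C)CC[C@@](C1=C(OC(=O)OCc2ccccc2)CCC1=O)(O)C(C)C | intermediate
16 | cyclobutane photoadduct: benzyl 10-hydroxy-7-methyl-2-oxo-10-(propan-2-yl)tricyclo[5.3.0.0(1,5)]decan-5-yl carbonate, all ring fusions cis, 10-hydroxyl cis to the 7-methyl and to the C2 carbonyl carbon | O=C1CC[C@]2(OC(=O)OCc4ccccc4)C[C@@]3(C)CC[C@@](O)(C(C)C)[C@@]123 | intermediate
17 | cyclobutanol: 5,10-dihydroxy-7-methyl-10-(propan-2-yl)tricyclo[5.3.0.0(1,5)]decan-2-one, same configuration as 16 | O=C1CC[C@]2(O)C[C@@]3(C)CC[C@@](O)(C(C)C)[C@@]123 | intermediate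
18 | (3R,3aR,8aR)-3-hydroxy-8a-methyl-3-(propan-2-yl)octahydroazulene-4,7-dione | C1CC(=O)[C@@H]2[C@](C)(CC[C@@]2(O)C(C)C)CC1=O | intermediate
19 | (3R,3aS,4S,8aR)-3,4-dihydroxy-8a-methyl-3-(propan-2-yl)octahydroazulen-7(1H)-one | O=C1CC[C@H](O)[C@@H]2[C@](C)(CC[C@@]2(O)C(C)C)C1 | intermediate
20 | (3R,3aS,4S,8aR)-4-[(tert-butyldimethylsilyl)oxy]-3-hydroxy-8a-methyl-3-(propan-2-yl)octahydroazulen-7(1H)-one | O=C1CC[C@H](O[Si](C)(C)C(C)(C)C)[C@@H]2[C@](C)(CC[C@@]2(O)C(C)C)C1 | intermediate
21 | 4-hydroxybenzoic acid | OC(=O)c1ccc(O)cc1 | starting material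
22 | tert-butyldimethylsilyl 4-[(tert-butyldimethylsilyl)oxy]benzoate | CC(C)(C)[Si](C)(C)OC(=O)c1ccc(O[Si](C)(C)C(C)(C)C)cc1 | intermediate
23 | 4-[(tert-butyldimethylsilyl)oxy]benzoyl chloride | CC(C)(C)[Si](C)(C)Oc1ccc(cc1)C(Cl)=O | intermediate
24 | 4-[(tert-butyldimethylsilyl)oxy]benzoyl trifluoromethanesulfonate | CC(C)(C)[Si](C)(C)Oc1ccc(cc1)C(=O)OS(=O)(=O)C(F)(F)F | intermediate
25 | (3R,3aS,4S,8aR)-4-[(tert-butyldimethylsilyl)oxy]-8a-methyl-7-oxo-3-(propan-2-yl)decahydroazulen-3-yl 4-[(tert-butyldimethylsilyl)oxy]benzoate | O=C1CC[C@H](O[Si](C)(C)C(C)(C)C)[C@@H]2[C@](C)(CC[C@@]2(OC(=O)c3ccc(O[Si](C)(C)C(C)(C)C)cc3)C(C)C)C1 | intermediate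
26 | (3R,3aS,4S,8aR)-4-[(tert-butyldimethylsilyl)oxy]-8a-methyl-3-(propan-2-yl)-7-[(trimethylsilyl)oxy]-1,2,3,3a,4,5,8,8a-octahydroazulen-3-yl 4-[(tert-butyldimethylsilyl)oxy]benzoate | C[Si](C)(C)OC1=CC[C@H](O[Si](C)(C)C(C)(C)C)[C@@H]2[C@](C)(CC[C@@]2(OC(=O)c3ccc(O[Si](C)(C)C(C)(C)C)cc3)C(C)C)C1 | intermediate
27 | (3R,3aS,4S,8aR)-4-[(tert-butyldimethylsilyl)oxy]-8a-methyl-7-oxo-3-(propan-2-yl)-1,2,3,3a,4,7,8,8a-octahydroazulen-3-yl 4-[(tert-butyldimethylsilyl)oxy]benzoate | O=C1C=C[C@H](O[Si](C)(C)C(C)(C)C)[C@@H]2[C@](C)(CC[C@@]2(OC(=O)c3ccc(O[Si](C)(C)C(C)(C)C)cc3)C(C)C)C1 | intermediate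
28 | (3R,3aS,4R,8aR)-4-[(tert-butyldimethylsilyl)oxy]-6-iodo-8a-methyl-7-oxo-3-(propan-2-yl)-1,2,3,3a,4,7,8,8a-octahydroazulen-3-yl 4-[(tert-butyldimethylsilyl)oxy]benzoate | O=C1C(I)=C[C@H](O[Si](C)(C)C(C)(C)C)[C@@H]2[C@](C)(CC[C@@]2(OC(=O)c3ccc(O[Si](C)(C)C(C)(C)C)cc3)C(C)C)C1 | intermediate
29 | (3R,3aS,4S,8aR)-4-[(tert-butyldimethylsilyl)oxy]-6,8a-dimethyl-7-oxo-3-(propan-2-yl)-1,2,3,3a,4,7,8,8a-octahydroazulen-3-yl 4-[(tert-butyldimethylsilyl)oxy]benzoate | CC1=C[C@H](O[Si](C)(C)C(C)(C)C)[C@@H]2[C@](C)(CC[C@@]2(OC(=O)c3ccc(O[Si](C)(C)C(C)(C)C)cc3)C(C)C)CC1=O | intermediate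
30 | (3R,3aS,4S,8aR)-4-hydroxy-6,8a-dimethyl-7-oxo-3-(propan-2-yl)-1,2,3,3a,4,7,8,8a-octahydroazulen-3-yl 4-hydroxybenzoate | CC1=C[C@H](O)[C@@H]2[C@](C)(CC[C@@]2(OC(=O)c2ccc(O)cc2)C(C)C)CC1=O | target

**Step count and risks**

Total: 20 steps. Longest linear sequence: 19 steps (steps 1–14 and 16–20, from compound 1); step 15 is a one-step side branch.

Steps most likely to fail:

Step 12. Facial control would be lost if the hydroxyl–carbonyl hydrogen bond does not hold the rotamer during the first C–C bond formation, which would give the C8a epimer. Crossed instead of straight closure, transfer of the carbonate onto the free tertiary hydroxyl before irradiation, or aldol reversal of the tertiary ketol during the base equilibration could also erode the step.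

Step 9. β-Elimination of triethylsilanolate from the ketone enolate may compete with the ring closure, and the alkoxide may also open the product. The fallback sets out from 12 and replaces the alkoxide-driven condensation by a soft-enolisation C-acylation of an activated amide. Saponification (LiOH, THF/H2O) gives (6S)-9-methyl-4-oxo-6-(propan-2-yl)-6-[(triethylsilyl)oxy]dec-9-enoic acid F1. 1-(Methanesulfonyl)-1H-benzotriazole and Et3N convert it into (6S)-1-(1H-benzotriazol-1-yl)-9-methyl-6-(propan-2-yl)-6-[(triethylsilyl)oxy]dec-9-ene-1,4-dione F2. MgBr2·OEt2 with iPr2NEt in CH2Cl2 then closes the ring through the magnesium enolate without a strong base and returns to 13.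

Step 16. The very hindered tertiary hydroxyl may fail to acylate, or the tertiary carbinol may ionise and eliminate under the electrophilic conditions. The fallback sets out from 20 and acylates a metal alkoxide after masking the ketone. Ketalisation with 1,2-bis(trimethylsilyloxy)ethane and catalytic Me3SiOTf (CH2Cl2, −78 °C) gives the ethylene ketal of 20 (1,3-dioxolane at C7) F3. MeMgBr (1 equiv, THF, 0 °C) forms the bromomagnesium alkoxide, which is less prone to silyl migration than an alkali alkoxide, and 23 acylates it to the ethylene ketal of 25 (1,3-dioxolane at C7) F4. PPTS in aqueous acetone removes the ketal and returns to 25.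

Further compounds
F1 | step 9 | (6S)-9-methyl-4-oxo-6-(propan-2-yl)-6-[(triethylsilyl)oxy]dec-9-enoic acid | CC(=C)CC[C@@](CC(=O)CCC(=O)O)(O[Si](CC)(CC)CC)C(C)C
F2 | step 9 | (6S)-1-(1H-benzotriazol-1-yl)-9-methyl-6-(propan-2-yl)-6-[(triethylsilyl)oxy]dec-9-ene-1,4-dione | CC(=C)CC[C@@](CC(=O)CCC(=O)n1nnc2ccccc12)(O[Si](CC)(CC)CC)C(C)C
F3 | step 16 | ethylene ketal of 20 (1,3-dioxolane at C7) | C14(OCCO4)CC[C@H](O[Si](C)(C)C(C)(C)C)[C@@H]2[C@](C)(CC[C@@]2(O)C(C)C)C1
F4 | step 16 | ethylene ketal of 25 (1,3-dioxolane at C7) | C14(OCCO4)CC[C@H](O[Si](C)(C)C(C)(C)C)[C@@H]2[C@](C)(CC[C@@]2(OC(=O)c3ccc(O[Si](C)(C)C(C)(C)C)cc3)C(C)C)C1
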